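**Retrosynthetic overview**

1. Target ⇒ its tris-silyl ether; the side-chain CH2OH is made last from the (E)-methyl of an 8-prenyl group by SeO2 allylic oxidation.
2. C2–aryl bond and the only stereocentre ⇒ enantioselective Pd-catalysed 1,4-addition of a 3,4-bis(silyloxy)phenylboronic acid (ring B, from 4-bromocatechol) to a 7-silyloxy-8-prenylchromone.
3. Chromone ⇒ key step in one flask: Diels–Alder benzannulation of a 2-prenyl Chan-type diene with but-3-yn-2-one builds ring A, then aminomethylenation and acid cyclisation close ring C.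
4. Diene ⇒ methyl acetoacetate + prenyl bromide, so the prenyl group is fixed between the two future oxygens (C8) before any ring exists.
5. Ring order: A, then C, in the same operation; ring B is bought.

Assumption: but-3-yn-2-one, 4-bromocatechol, t-BuOCH(NMe2)2 and (R)-t-BuPyOx [(R)-4-tert-butyl-2-(pyridin-2-yl)-4,5-dihydrooxazole] are treated as catalogue chemicals.

**Route**

Step 1
Reactants: 1 methyl acetoacetate; 2 prenyl bromide (1-bromo-3-methylbut-2-ene)
Product: 3 methyl 2-acetyl-5-methylhex-4-enoate (racemic)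
Conditions: K2CO3, acetone, reflux
Reagents that add atoms: none
Why: Acetoacetic ester alkylation, in which the soft potassium enolate of 1 is C-alkylated at the primary carbon of the allylic bromide; the new α-stereocentre is racemic and disappears in step 2.

Step 2
Reactants: 3 methyl 2-acetyl-5-methylhex-4-enoate
Product: 5 Chan-type diene 1-methoxy-2-(3-methylbut-2-en-1-yl)-1,3-bis(trimethylsilyloxy)buta-1,3-diene, via silyl enol ether 4 (not isolated)
Conditions: Me3SiOTf (2.3 equiv), Et3N (2.6 equiv), Et2O, 0 → 25 °C; filter, concentrate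
Reagents that add atoms: trimethylsilyl trifluoromethanesulfonate, C[Si](C)(C)OS(=O)(=O)C(F)(F)F
Why: Double O-silylation of a β-ketoester (one-flask Simchen variant of Chan's diene synthesis), in which the ketone enol is silylated first to give 4 and Me3SiOTf/Et3N then converts the ester into the silyl ketene acetal by γ-deprotonation; no stereocentre is involved and the ketene-acetal geometry does not matter for the cycloaddition.

Step 3 (key step)
Reactants: 5 Chan-type diene; 6 but-3-yn-2-one
Product: 10 chromone phenol 7-hydroxy-8-(3-methylbut-2-en-1-yl)-4H-chromen-4-one, via Diels–Alder cycloadduct 7 (not isolated), via bis-silylated aryl ketone 8 (not isolated), via enaminone 9 (not isolated)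
Conditions: PhMe, 25 → 60 °C; then t-BuOCH(NMe2)2, 80 °C; then 2 M HCl, THF, 25 °C
Reagents that add atoms: tert-butoxybis(dimethylamino)methane (Bredereck's reagent), CN(C)C(OC(C)(C)C)N(C)C
Why: Diels–Alder benzannulation of a 1-alkoxy-1,3-bis(silyloxy)diene with an alkynone (Brassard/Chan type; the nucleophilic CH2 terminus bonds to the alkyne β-carbon, so after loss of methanol the acetyl group sits ortho to the ketene-acetal oxygen and the prenyl group lies between the two oxygens) builds ring A, and aminomethylenation of the acetyl group followed by acid-induced addition–elimination of the ortho phenol (enaminone chromone synthesis) closes ring C in the same flask; no stereocentre survives.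

Step 4
Reactants: 10 chromone phenol
Product: 11 silyl-protected chromone 7-[(tert-butyldimethylsilyl)oxy]-8-(3-methylbut-2-en-1-yl)-4H-chromen-4-one
Conditions: t-BuMe2SiCl, imidazole, DMF, 25 °C
Reagents that add atoms: tert-butyldimethylsilyl chloride, CC(C)(C)[Si](C)(C)Cl
Why: Silyl ether formation (Corey imidazole protocol) masks the acidic 7-phenol so that it neither protonates the aryl–palladium species in step 7 nor interferes with the selenium oxidation in step 8.

Step 5
Reactants: 12 4-bromocatechol (4-bromobenzene-1,2-diol)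
Product: 13 aryl bromide 4-bromo-1,2-bis[(tert-butyldimethylsilyl)oxy]benzene
Conditions: t-BuMe2SiCl (2.4 equiv), imidazole, DMF, 25 °C
Reagents that add atoms: tert-butyldimethylsilyl chloride, CC(C)(C)[Si](C)(C)Cl
Why: Silyl ether formation on both catechol hydroxyls gives a ring B unit that tolerates n-BuLi and is unmasked together with the 7-O-silyl group in step 9.

Step 6
Reactants: 13 aryl bromide
Product: 16 arylboronic acid {3,4-bis[(tert-butyldimethylsilyl)oxy]phenyl}boronic acid, via aryllithium 14 (not isolated), via lithium aryltriisopropoxyborate 15 (not isolated)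
Conditions: n-BuLi, THF, −78 °C; B(Oi-Pr)3, −78 → 0 °C; then 1 M HCl, 0 °C
Reagents that add atoms: triisopropyl borate, CC(C)OB(OC(C)C)OC(C)C; water, O
Why: Bromine–lithium exchange followed by borylation with a trialkyl borate and hydrolysis gives the boronic acid, and because lithium sits meta and para to the silyloxy groups no 1,3-silyl shift can occur.

Step 7
Reactants: 11 silyl-protected chromone; 16 arylboronic acid
Product: 17 tris-silylated prenylflavanone (2S)-2-{3,4-bis[(tert-butyldimethylsilyl)oxy]phenyl}-7-[(tert-butyldimethylsilyl)oxy]-8-(3-methylbut-2-en-1-yl)-2,3-dihydro-4H-chromen-4-one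
Conditions: Pd(OCOCF3)2 (5 mol %), (R)-t-BuPyOx (6 mol %), NH4PF6 (30 mol %), H2O (5 equiv), ClCH2CH2Cl, 60 °C
Reagents that add atoms: none
Why: Enantioselective conjugate addition of an arylboronic acid to a chromone catalysed by cationic divalent palladium with a pyridine–oxazoline ligand (Stoltz-type Hayashi–Miyaura addition), in which the (R)-ligand, chosen as the mirror image of the one that gives (2R)-flavanones by analogy with the cyclic-enone facial model, directs aryl insertion to the face that gives the (2S) centre before water protonates the palladium enolate.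

Step 8
Reactants: 17 tris-silylated prenylflavanone
Product: 18 tris-silylated allylic alcohol (2S)-2-{3,4-bis[(tert-butyldimethylsilyl)oxy]phenyl}-7-[(tert-butyldimethylsilyl)oxy]-8-[(2E)-4-hydroxy-3-methylbut-2-en-1-yl]-2,3-dihydro-4H-chromen-4-one
Conditions: SeO2 (0.5 equiv), t-BuOOH (3 equiv), CH2Cl2, 0 → 25 °C
Reagents that add atoms: selenium dioxide (oxygen donor), O=[Se]=O; tert-butyl hydroperoxide (terminal oxidant), CC(C)(C)OO
Why: Riley–Sharpless allylic oxidation, in which the ene reaction of SeO2 followed by a [2,3]-sigmatropic shift delivers oxygen to the methyl group trans to the ArCH2 chain and so fixes the E geometry, while the silyl ethers, the ketone and C2 are untouched at room temperature.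

Step 9
Reactants: 18 tris-silylated allylic alcohol
Product: 19 target (2S)-2-(3,4-dihydroxyphenyl)-7-hydroxy-8-[(2E)-4-hydroxy-3-methylbut-2-en-1-yl]-2,3-dihydro-4H-chromen-4-one
Conditions: Et3N·3HF, THF, 25 °C
Reagents that add atoms: none
Why: Fluoride-mediated cleavage of the three aryl silyl ethers under mildly acidic conditions, which avoids the phenoxide/enolate retro-oxa-Michael ring opening that would racemise C2 and leaves the allylic alcohol intact.

**Compound list**

1 | methyl acetoacetate | CC(=O)CC(=O)OC | starting material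
2 | prenyl bromide (1-bromo-3-methylbut-2-ene) | CC(C)=CCBr | starting material
3 | methyl 2-acetyl-5-methylhex-4-enoate (racemic) | CC(=O)C(CC=C(C)C)C(=O)OC | intermediate
4 | methyl 5-methyl-2-[1-(trimethylsilyloxy)ethylidene]hex-4-enoate (E/Z mixture, not isolated) | CC(O[Si](C)(C)C)=C(CC=C(C)C)C(=O)OC | intermediate
5 | 1-methoxy-2-(3-methylbut-2-en-1-yl)-1,3-bis(trimethylsilyloxy)buta-1,3-diene (ketene-acetal geometry unassigned) | C=C(O[Si](C)(C)C)C(CC=C(C)C)=C(OC)O[Si](C)(C)C | intermediate
6 | but-3-yn-2-one | CC(=O)C#C | starting material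
7 | 1-[6-methoxy-5-(3-methylbut-2-en-1-yl)-4,6-bis(trimethylsilyloxy)cyclohexa-1,4-dien-1-yl]ethan-1-one (racemic, not isolated) | CC(=O)C1=CCC(O[Si](C)(C)C)=C(CC=C(C)C)C1(OC)O[Si](C)(C)C | intermediate
8 | 1-[3-(3-methylbut-2-en-1-yl)-2,4-bis(trimethylsilyloxy)phenyl]ethan-1-one (not isolated) | CC(=O)c1ccc(O[Si](C)(C)C)c(CC=C(C)C)c1O[Si](C)(C)C | intermediate
9 | (2E)-3-(dimethylamino)-1-[3-(3-methylbut-2-en-1-yl)-2,4-bis(trimethylsilyloxy)phenyl]prop-2-en-1-one (not isolated) | CN(C)/C=C/C(=O)c1ccc(O[Si](C)(C)C)c(CC=C(C)C)c1O[Si](C)(C)C | intermediate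
10 | 7-hydroxy-8-(3-methylbut-2-en-1-yl)-4H-chromen-4-one | O=c1ccoc2c(CC=C(C)C)c(O)ccc12 | intermediate
11 | 7-[(tert-butyldimethylsilyl)oxy]-8-(3-methylbut-2-en-1-yl)-4H-chromen-4-one | O=c1ccoc2c(CC=C(C)C)c(O[Si](C)(C)C(C)(C)C)ccc12 | intermediate
12 | 4-bromocatechol (4-bromobenzene-1,2-diol) | Oc1ccc(Br)cc1O | starting material
13 | 4-bromo-1,2-bis[(tert-butyldimethylsilyl)oxy]benzene | Brc1ccc(O[Si](C)(C)C(C)(C)C)c(O[Si](C)(C)C(C)(C)C)c1 | intermediate
14 | {3,4-bis[(tert-butyldimethylsilyl)oxy]phenyl}lithium (not isolated) | [Li]c1ccc(O[Si](C)(C)C(C)(C)C)c(O[Si](C)(C)C(C)(C)C)c1 | intermediate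
15 | lithium {3,4-bis[(tert-butyldimethylsilyl)oxy]phenyl}tri(propan-2-yloxy)borate (not isolated) | [Li+].CC(C)O[B-](OC(C)C)(OC(C)C)c1ccc(O[Si](C)(C)C(C)(C)C)c(O[Si](C)(C)C(C)(C)C)c1 | intermediate
16 | {3,4-bis[(tert-butyldimethylsilyl)oxy]phenyl}boronic acid | OB(O)c1ccc(O[Si](C)(C)C(C)(C)C)c(O[Si](C)(C)C(C)(C)C)c1 | intermediate
17 | (2S)-2-{3,4-bis[(tert-butyldimethylsilyl)oxy]phenyl}-7-[(tert-butyldimethylsilyl)oxy]-8-(3-methylbut-2-en-1-yl)-2,3-dihydro-4H-chromen-4-one | CC(C)=CCc1c(O[Si](C)(C)C(C)(C)C)ccc2c1O[C@H](c1ccc(O[Si](C)(C)C(C)(C)C)c(O[Si](C)(C)C(C)(C)C)c1)CC2=O | intermediate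
18 | (2S)-2-{3,4-bis[(tert-butyldimethylsilyl)oxy]phenyl}-7-[(tert-butyldimethylsilyl)oxy]-8-[(2E)-4-hydroxy-3-methylbut-2-en-1-yl]-2,3-dihydro-4H-chromen-4-one | C/C(=C\Cc1c(O[Si](C)(C)C(C)(C)C)ccc2c1O[C@H](c1ccc(O[Si](C)(C)C(C)(C)C)c(O[Si](C)(C)C(C)(C)C)c1)CC2=O)CO | intermediate
19 | (2S)-2-(3,4-dihydroxyphenyl)-7-hydroxy-8-[(2E)-4-hydroxy-3-methylbut-2-en-1-yl]-2,3-dihydro-4H-chromen-4-one | C/C(=C\Cc1c(O)ccc2c1O[C@H](c1ccc(O)c(O)c1)CC2=O)CO | target

**Step count and risks**

Total: 9 steps. Longest linear sequence: 7 steps (1, 2, 3, 4, 7, 8, 9); steps 5 and 6 form the ring B branch.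

The three steps most likely to fail are steps 3, 7 and 8.

Step 3: the tetrasubstituted ketene-acetal diene may be too hindered or too labile for a clean cycloaddition, and the telescoped aminomethylenation has not been run on the crude silylated ketone. The fallback buys ring A instead of building it and sets out from prenyl bromide 2. Commercial 2,4-dihydroxyacetophenone is C-prenylated with 2 in aqueous KOH at 0–25 °C, the carbon between the two hydroxyls being the most nucleophilic, to give 1-[2,4-dihydroxy-3-(3-methylbut-2-en-1-yl)phenyl]ethan-1-one F1 after separation from the 5-prenyl and O-prenyl isomers. Heating F1 with t-BuOCH(NMe2)2 gives (2E)-3-(dimethylamino)-1-[2,4-dihydroxy-3-(3-methylbut-2-en-1-yl)phenyl]prop-2-en-1-one F2, which closes with dilute HCl in CH2Cl2. The fallback comes back to the route at chromone 10.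

Step 7: the 7-silyloxy chromone is an electron-rich, sluggish acceptor, so conversion or enantiomeric excess may be too low, and the ligand antipode is assigned by analogy only. The fallback replaces asymmetric catalysis by resolution and sets out from 11 and 16. Racemic addition with Pd(OCOCF3)2 and 2,2'-bipyridine gives rac-2-{3,4-bis[(tert-butyldimethylsilyl)oxy]phenyl}-7-[(tert-butyldimethylsilyl)oxy]-8-(3-methylbut-2-en-1-yl)-2,3-dihydro-4H-chromen-4-one F3. Kinetic resolution by Noyori transfer hydrogenation with RuCl[(R,R)-TsDPEN](p-cymene) in HCO2H/Et3N reduces the (2R)-ketone to (2R,4R)-2-{3,4-bis[(tert-butyldimethylsilyl)oxy]phenyl}-7-[(tert-butyldimethylsilyl)oxy]-8-(3-methylbut-2-en-1-yl)-3,4-dihydro-2H-chromen-4-ol F4. The unreacted (2S)-ketone is separated by chromatography in at most 50 % yield, and the fallback comes back to the route at 17.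

Step 8: over-oxidation to the enal, incomplete conversion or attack at C3 of the flavanone can erode the yield. The fallback builds the oxidised terminus by olefin metathesis and sets out from 17. Cross-metathesis with methacrolein using the second-generation Hoveyda–Grubbs catalyst in CH2Cl2 at 40 °C exchanges the isopropylidene end and gives (2E)-4-[(2S)-2-{3,4-bis[(tert-butyldimethylsilyl)oxy]phenyl}-7-[(tert-butyldimethylsilyl)oxy]-4-oxo-3,4-dihydro-2H-chromen-8-yl]-2-methylbut-2-enal F5, the E isomer being strongly favoured for this class of enal. Aldehyde-selective reduction with NaBH4 in THF/MeOH at −78 °C, at which the electron-rich aryl ketone is much slower, brings the fallback back to the route at 18.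

**Further compounds**

F1 | step 3 | 1-[2,4-dihydroxy-3-(3-methylbut-2-en-1-yl)phenyl]ethan-1-one | CC(=O)c1ccc(O)c(CC=C(C)C)c1O
F2 | step 3 | (2E)-3-(dimethylamino)-1-[2,4-dihydroxy-3-(3-methylbut-2-en-1-yl)phenyl]prop-2-en-1-one | CN(C)/C=C/C(=O)c1ccc(O)c(CC=C(C)C)c1O
F3 | step 7 | rac-2-{3,4-bis[(tert-butyldimethylsilyl)oxy]phenyl}-7-[(tert-butyldimethylsilyl)oxy]-8-(3-methylbut-2-en-1-yl)-2,3-dihydro-4H-chromen-4-one | CC(C)=CCc1c(O[Si](C)(C)C(C)(C)C)ccc2c1OC(c1ccc(O[Si](C)(C)C(C)(C)C)c(O[Si](C)(C)C(C)(C)C)c1)CC2=O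
F4 | step 7 | (2R,4R)-2-{3,4-bis[(tert-butyldimethylsilyl)oxy]phenyl}-7-[(tert-butyldimethylsilyl)oxy]-8-(3-methylbut-2-en-1-yl)-3,4-dihydro-2H-chromen-4-ol | CC(C)=CCc1c(O[Si](C)(C)C(C)(C)C)ccc2c1O[C@@H](c1ccc(O[Si](C)(C)C(C)(C)C)c(O[Si](C)(C)C(C)(C)C)c1)C[C@H]2O
F5 | step 8 | (2E)-4-[(2S)-2-{3,4-bis[(tert-butyldimethylsilyl)oxy]phenyl}-7-[(tert-butyldimethylsilyl)oxy]-4-oxo-3,4-dihydro-2H-chromen-8-yl]-2-methylbut-2-enal | C/C(=C\Cc1c(O[Si](C)(C)C(C)(C)C)ccc2c1O[C@H](c1ccc(O[Si](C)(C)C(C)(C)C)c(O[Si](C)(C)C(C)(C)C)c1)CC2=O)C=O
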